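**Retrosynthetic overview**

1. Target 30 ⇒ ester C–O bond (Yamaguchi) between 4-O-TBS-vanillic acid 27 and hydroazulene diol 24; the C8 carbinol comes from hydroxyl-directed reduction, the C5 oxygen from singlet-oxygen [4+2] addition to the ring dienol ether of enone 18.
2. Enone 18 ⇒ trans-hydroazulenone 14 ⇒ cis-decalin hydroxy mesylate 13, by one semipinacol 1,2-shift that contracts one six-membered ring to the cyclopentane and expands the other to the cycloheptanone.
3. 13 ⇒ octalone 8 (isopropyl addition, hydroxyl-directed osmylation on the same face) ⇒ Robinson annulation of 2-methylcyclohexanone with methyl vinyl ketone through a chiral imine; the quaternary carbon is the only stereocentre set by an external chiral source, all others are relayed from it.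
4. Enabling feature: in 13 (ring A = C1–C4, C4a, C8a; ring B = C4a, C5–C8, C8a) the equatorial C1–OMs bond of chair ring A is antiperiplanar to the ring-fusion bond C8a–C4a, and the fusion atom C8a carries the free hydroxyl that becomes the carbonyl.
5. Order of ring formation: cyclohexane of 1 (bought) → second cyclohexane (step 2) → five- and seven-membered rings together (step 6).

Key step: step 6

Remark: compounds 6–13 carry naphthalene numbering, compounds 14–30 azulene numbering (C1 = carbinol carbon with isopropyl, C3a = methyl-bearing fusion carbon, C8 = carbon that ends as the ester carbinol, C8a = fusion CH); racemic 1 is usable because its stereocentre is erased in the enamine tautomer of the imine.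

Step 1
Reactants: 1 2-methylcyclohexanone (racemic); 2 (R)-1-phenylethylamine; 3 methyl vinyl ketone
Product: 6 (S)-2-methyl-2-(3-oxobutyl)cyclohexan-1-one, via chiral imine 4 (not isolated), via Michael-adduct imine 5 (not isolated)
Conditions: TsOH (cat.), toluene, reflux (–H2O); then 3, THF, 25 °C; then aq. AcOH, 25 °C
Reagents that add atoms: water, O
Why: Deracemizing Michael addition of a chiral imine: 4 reacts through its more substituted secondary enamine tautomer, the (R)-phenylethyl group shields one face so that the new quaternary carbon should form with (S) configuration, and hydrolysis returns the amine.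

Step 2
Reactants: 6 (S)-2-methyl-2-(3-oxobutyl)cyclohexan-1-one
Product: 8 (S)-4a-methyl-4,4a,5,6,7,8-hexahydronaphthalen-2(3H)-one, via cis-ketol 7 (not isolated)
Conditions: NaOMe (cat.), MeOH, 60 °C
Reagents that add atoms: none
Why: Intramolecular aldol condensation (second stage of the Robinson annulation) closes the second six-membered ring; the quaternary centre cannot enolize and is untouched.

Step 3
Reactants: 8 (S)-4a-methyl-4,4a,5,6,7,8-hexahydronaphthalen-2(3H)-one
Product: 9 (2R,4aS)-4a-methyl-2-(propan-2-yl)-2,3,4,4a,5,6,7,8-octahydronaphthalen-2-ol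
Conditions: i-PrMgCl, CeCl3, THF, –78 → 0 °C
Reagents that add atoms: isopropylmagnesium chloride, CC(C)[Mg]Cl
Why: Cerium-mediated 1,2-addition to the enone (enolization and 1,4-addition suppressed); axial attack on the face opposite the angular methyl, as is usual for angularly methylated octalones, should place the new hydroxyl cis to the 4a-methyl group.

Step 4
Reactants: 9 (2R,4aS)-4a-methyl-2-(propan-2-yl)-2,3,4,4a,5,6,7,8-octahydronaphthalen-2-ol
Product: 12 (1R,2R,4aS,8aR)-4a-methyl-2-(propan-2-yl)-2-[(trimethylsilyl)oxy]decahydronaphthalene-1,8a-diol, via osmate ester 10 (not isolated), via silylated osmate ester 11 (not isolated)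
Conditions: OsO4 (1.05 equiv), TMEDA, CH2Cl2, –78 °C; N-(trimethylsilyl)imidazole, 25 °C; H2N(CH2)2NH2, 25 °C
Reagents that add atoms: osmium tetroxide, O=[Os](=O)(=O)=O; N-(trimethylsilyl)imidazole, C[Si](C)(C)n1ccnc1
Why: Hydrogen-bond-directed dihydroxylation: the OsO4–TMEDA complex is held by the tertiary allylic hydroxyl and should add to C1=C8a on that face, so that C1–O and C8a–O end cis to C2–O and to the angular methyl; while the new diol is masked as the osmate ester the only free hydroxyl (C2) is silylated, and ligand exchange with the diamine then releases the diol.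

Step 5
Reactants: 12 (1R,2R,4aS,8aR)-4a-methyl-2-(propan-2-yl)-2-[(trimethylsilyl)oxy]decahydronaphthalene-1,8a-diol
Product: 13 (1R,2R,4aS,8aR)-8a-hydroxy-4a-methyl-2-(propan-2-yl)-2-[(trimethylsilyl)oxy]decahydronaphthalen-1-yl methanesulfonate
Conditions: MsCl, Et3N, CH2Cl2, –20 → 0 °C
Reagents that add atoms: methanesulfonyl chloride, CS(=O)(=O)Cl
Why: Sulfene-type mesylation selects the only secondary hydroxyl (C1); the ring-fusion tertiary hydroxyl at C8a should not react.

Step 6
Reactants: 13 (1R,2R,4aS,8aR)-8a-hydroxy-4a-methyl-2-(propan-2-yl)-2-[(trimethylsilyl)oxy]decahydronaphthalen-1-yl methanesulfonate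
Product: 14 (1R,3aS,8aR)-3a-methyl-1-(propan-2-yl)-1-[(trimethylsilyl)oxy]-2,3,3a,4,5,6,7,8a-octahydroazulen-8(1H)-one (trans-fused)
Conditions: Et2AlCl (2 equiv), CH2Cl2, –78 → 0 °C; then aq. KNaC4H4O6
Reagents that add atoms: none
Why: Et2AlCl converts the C8a hydroxyl into an aluminium alkoxide and activates the mesylate, and the C8a–C4a ring-fusion bond, antiperiplanar to the equatorial C1–OMs bond, migrates to C1 while C8a becomes the ketone (semipinacol rearrangement). The closest known reaction type is the organoaluminium- or base-promoted 1,2-shift of cis-1,2-diol monosulfonates, as used to turn cis-decalins into hydroazulenones. Both new rings arise from this one shift: the five-membered ring (old C1, C2, C3, C4, C4a) by contraction of ring A through loss of C8a, and the seven-membered ring (old C8a, C8, C7, C6, C5, C4a, C1) by expansion of ring B through insertion of C1. The new stereocentre (old C1, azulene C8a) forms with inversion because C4a attacks from the side opposite the leaving group and itself migrates with retention, so the all-cis arrangement of 13 should translate into the trans ring fusion with the C1 oxygen cis to the angular methyl. The step needs C8a–C4a to migrate rather than C8a–C8 or C2–C3: the chair of ring A, fixed by the equatorial isopropyl group, holds the mesylate equatorial (anti to C8a–C4a, gauche to C8a–C8), and the silyl ether at C2 leaves the C8a alkoxide as the only oxygen able to push.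

Step 7
Reactants: 14 (1R,3aS,8aR)-3a-methyl-1-(propan-2-yl)-1-[(trimethylsilyl)oxy]-2,3,3a,4,5,6,7,8a-octahydroazulen-8(1H)-one
Product: 16 (1R,3aS,8aR)-3a-methyl-1-(propan-2-yl)-1-[(trimethylsilyl)oxy]-2,3,3a,4,5,8a-hexahydroazulen-8(1H)-one, via silyl enol ether 15 (not isolated)
Conditions: LiN(i-Pr)2, THF, –78 °C; Me3SiCl; then Pd(OAc)2 (10 mol %), O2 (1 atm), DMSO, 25 °C
Reagents that add atoms: none
Why: Saegusa–Ito oxidation: kinetic deprotonation should occur at the C7 methylene (the C8a methine lies between two fully substituted carbons), and palladium-mediated dehydrosilylation of 15 gives the C6=C7 enone.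

Step 8
Reactants: 16 (1R,3aS,8aR)-3a-methyl-1-(propan-2-yl)-1-[(trimethylsilyl)oxy]-2,3,3a,4,5,8a-hexahydroazulen-8(1H)-one
Product: 18 (1R,3aS,8aR)-3a,6-dimethyl-1-(propan-2-yl)-1-[(trimethylsilyl)oxy]-2,3,3a,4,5,8a-hexahydroazulen-8(1H)-one, via methylated silyl enol ether 17 (not isolated)
Conditions: Me2CuLi (from MeLi, CuI), Me3SiCl, THF, –78 °C; then Pd(OAc)2 (10 mol %), O2 (1 atm), DMSO, 25 °C
Reagents that add atoms: lithium dimethylcuprate, [Li+].C[Cu-]C
Why: Cuprate conjugate addition places the methyl group on C6, the enolate is trapped regiospecifically as its silyl ether, and a second Saegusa–Ito oxidation restores the enone, erasing the transient C6 stereocentre.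

Step 9
Reactants: 18 (1R,3aS,8aR)-3a,6-dimethyl-1-(propan-2-yl)-1-[(trimethylsilyl)oxy]-2,3,3a,4,5,8a-hexahydroazulen-8(1H)-one
Product: 19 8-[(tert-butyldimethylsilyl)oxy]-3a,6-dimethyl-1-(propan-2-yl)-1-[(trimethylsilyl)oxy]-1,2,3,3a,4,8a-hexahydroazulene (5,7-diene; configuration as in 18)
Conditions: TBSOTf, Et3N, CH2Cl2, 0 → 25 °C
Reagents that add atoms: tert-butyldimethylsilyl trifluoromethanesulfonate, CC(C)(C)[Si](C)(C)OS(=O)(=O)C(F)(F)F
Why: Soft enolization of the enone should give the thermodynamic, fully endocyclic 1-siloxy-1,3-diene by γ-deprotonation at C5; the hindered α′ methine C8a should stay untouched.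

Step 10
Reactants: 19 8-[(tert-butyldimethylsilyl)oxy]-3a,6-dimethyl-1-(propan-2-yl)-1-[(trimethylsilyl)oxy]-1,2,3,3a,4,8a-hexahydroazulene
Product: 22 (1R,3aR,5S,8aR)-1,5-dihydroxy-3a,6-dimethyl-1-(propan-2-yl)-2,3,3a,4,5,8a-hexahydroazulen-8(1H)-one, via endoperoxide 20 (not isolated), via silyl-protected hydroxy enone 21 (not isolated)
Conditions: O2, tetraphenylporphyrin (cat.), visible light, CH2Cl2, –78 °C; thiourea, MeOH, –78 → 25 °C; citric acid, MeOH/H2O, 25 °C
Reagents that add atoms: dioxygen, O=O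
Why: Singlet-oxygen [4+2] cycloaddition to the s-cis ring diene (known for 1-siloxy-1,3-dienes as a route to γ-hydroxy enones) should occur on the face opposite the angular 3a-methyl group and so set C5; thiourea cleaves the O–O bond, the silyl hemiketal collapses to the enone, and mild acid removes the tertiary trimethylsilyl ether.

Step 11
Reactants: 22 (1R,3aR,5S,8aR)-1,5-dihydroxy-3a,6-dimethyl-1-(propan-2-yl)-2,3,3a,4,5,8a-hexahydroazulen-8(1H)-one
Product: 23 (1R,3aR,5S,8aR)-5-[(tert-butyldimethylsilyl)oxy]-1-hydroxy-3a,6-dimethyl-1-(propan-2-yl)-2,3,3a,4,5,8a-hexahydroazulen-8(1H)-one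
Conditions: TBSCl, imidazole, DMF, 0 → 25 °C
Reagents that add atoms: tert-butyldimethylsilyl chloride, CC(C)(C)[Si](C)(C)Cl
Why: Silylation under these conditions is selective for the secondary allylic hydroxyl over the tertiary one.

Step 12
Reactants: 23 (1R,3aR,5S,8aR)-5-[(tert-butyldimethylsilyl)oxy]-1-hydroxy-3a,6-dimethyl-1-(propan-2-yl)-2,3,3a,4,5,8a-hexahydroazulen-8(1H)-one
Product: 24 (1R,3aR,5S,8S,8aS)-5-[(tert-butyldimethylsilyl)oxy]-3a,6-dimethyl-1-(propan-2-yl)-1,2,3,3a,4,5,8,8a-octahydroazulene-1,8-diol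
Conditions: Me4NBH(OAc)3, MeCN/AcOH, –30 °C
Reagents that add atoms: none
Why: Evans–Saksena reduction: the triacetoxyborohydride exchanges onto the C1 hydroxyl and delivers hydride to the C8 carbonyl from the face of that hydroxyl, which should give the 1,3-anti diol (8S) by 1,2-reduction of the enone.

Step 13
Reactants: 25 vanillic acid (4-hydroxy-3-methoxybenzoic acid)
Product: 27 4-[(tert-butyldimethylsilyl)oxy]-3-methoxybenzoic acid, via bis-silyl derivative 26 (not isolated)
Conditions: TBSCl (2.2 equiv), imidazole, DMF, 25 °C; then AcOH/THF/H2O, 25 °C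
Reagents that add atoms: tert-butyldimethylsilyl chloride, CC(C)(C)[Si](C)(C)Cl
Why: Silylation of both acidic hydroxyls followed by selective hydrolysis of the labile silyl ester leaves only the phenol protected.

Step 14
Reactants: 24 (1R,3aR,5S,8S,8aS)-5-[(tert-butyldimethylsilyl)oxy]-3a,6-dimethyl-1-(propan-2-yl)-1,2,3,3a,4,5,8,8a-octahydroazulene-1,8-diol; 27 4-[(tert-butyldimethylsilyl)oxy]-3-methoxybenzoic acid
Product: 29 (1R,3aR,5S,8S,8aS)-5-[(tert-butyldimethylsilyl)oxy]-1-hydroxy-3a,6-dimethyl-1-(propan-2-yl)-1,2,3,3a,4,5,8,8a-octahydroazulen-8-yl 4-[(tert-butyldimethylsilyl)oxy]-3-methoxybenzoate, via mixed anhydride 28 (not isolated)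
Conditions: 2,4,6-Cl3C6H2COCl, Et3N, THF, 25 °C; then 24, DMAP, toluene, 60 °C
Reagents that add atoms: none
Why: Yamaguchi esterification through mixed anhydride 28 acylates the hindered secondary allylic alcohol with retention; the tertiary hydroxyl is inert.

Step 15
Reactants: 29 bis-silylated ester
Product: 30 (1R,3aR,5S,8S,8aS)-1,5-dihydroxy-3a,6-dimethyl-1-(propan-2-yl)-1,2,3,3a,4,5,8,8a-octahydroazulen-8-yl 4-hydroxy-3-methoxybenzoate (target)
Conditions: Bu4NF, AcOH, THF, 0 → 25 °C
Reagents that add atoms: none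
Why: Buffered fluoride desilylation should cleave the aryl and the secondary silyl ethers without touching the ester or the allylic system.

**Compound list**

1 | 2-methylcyclohexanone (racemic) | CC1CCCCC1=O | starting material
2 | (R)-1-phenylethylamine | C[C@@H](N)c1ccccc1 | starting material
3 | methyl vinyl ketone | CC(=O)C=C | starting material
4 | imine of 1 with 2 (C2 epimers) | CC1CCCCC1=N[C@H](C)c2ccccc2 | intermediate
5 | 4-[(1S)-1-methyl-2-{[(1R)-1-phenylethyl]imino}cyclohexyl]butan-2-one | CC(=O)CC[C@]1(C)CCCCC1=N[C@H](C)c2ccccc2 | intermediate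
6 | (S)-2-methyl-2-(3-oxobutyl)cyclohexan-1-one | CC(=O)CC[C@]1(C)CCCCC1=O | intermediate
7 | cis-fused 8a-hydroxy-4a-methyloctahydronaphthalen-2(1H)-one (OH and CH3 on the same face) | O=C1CC[C@]2(C)CCCC[C@]2(O)C1 | intermediate
8 | (S)-4a-methyl-4,4a,5,6,7,8-hexahydronaphthalen-2(3H)-one | O=C1C=C2CCCC[C@@]2(C)CC1 | intermediate
9 | (2R,4aS)-4a-methyl-2-(propan-2-yl)-2,3,4,4a,5,6,7,8-octahydronaphthalen-2-ol (OH cis to 4a-CH3) | O[C@]1(C(C)C)C=C2CCCC[C@@]2(C)CC1 | intermediate
10 | osmate ester of 9 (O1,O8a-bridged dioxo-osmium TMEDA chelate on the face of the free 2-OH) | O[C@@]1(C(C)C)CC[C@]2(C)CCCC[C@@]23O[Os-2]4(=O)(=O)([N+](C)(C)CC[N+]4(C)C)O[C@@H]13 | intermediate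
11 | 2-O-trimethylsilyl ether of osmate ester 10 | C[Si](C)(C)O[C@@]1(C(C)C)CC[C@]2(C)CCCC[C@@]23O[Os-2]4(=O)(=O)([N+](C)(C)CC[N+]4(C)C)O[C@@H]13 | intermediate
12 | (1R,2R,4aS,8aR)-4a-methyl-2-(propan-2-yl)-2-[(trimethylsilyl)oxy]decahydronaphthalene-1,8a-diol (cis-fused; 1-OH, 2-OSi, 8a-OH and 4a-CH3 on one face) | C[Si](C)(C)O[C@@]1(C(C)C)CC[C@]2(C)CCCC[C@]2(O)[C@H]1O | intermediate
13 | 1-O-methanesulfonate of 12 | C[Si](C)(C)O[C@@]1(C(C)C)CC[C@]2(C)CCCC[C@]2(O)[C@H]1OS(C)(=O)=O | intermediate
14 | (1R,3aS,8aR)-3a-methyl-1-(propan-2-yl)-1-[(trimethylsilyl)oxy]octahydroazulen-8(1H)-one (trans-fused; 1-OSi cis to 3a-CH3) | O=C1CCCC[C@@]2(C)CC[C@@](O[Si](C)(C)C)(C(C)C)[C@H]12 | intermediate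
15 | 8-trimethylsilyl enol ether of 14 (C7=C8) | C[Si](C)(C)OC1=CCCC[C@@]2(C)CC[C@@](O[Si](C)(C)C)(C(C)C)[C@H]12 | intermediate
16 | (1R,3aS,8aR)-3a-methyl-1-(propan-2-yl)-1-[(trimethylsilyl)oxy]-2,3,3a,4,5,8a-hexahydroazulen-8(1H)-one | O=C1C=CCC[C@@]2(C)CC[C@@](O[Si](C)(C)C)(C(C)C)[C@H]12 | intermediate
17 | 6-methyl 8-trimethylsilyl enol ether (C6 epimers) | C[Si](C)(C)OC1=CC(C)CC[C@@]2(C)CC[C@@](O[Si](C)(C)C)(C(C)C)[C@H]12 | intermediate
18 | (1R,3aS,8aR)-3a,6-dimethyl-1-(propan-2-yl)-1-[(trimethylsilyl)oxy]-2,3,3a,4,5,8a-hexahydroazulen-8(1H)-one | O=C1C=C(C)CC[C@@]2(C)CC[C@@](O[Si](C)(C)C)(C(C)C)[C@H]12 | intermediate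
19 | 8-(tert-butyldimethylsilyloxy)-5,7-diene (dienol ether of 18) | CC(C)(C)[Si](C)(C)OC1=CC(C)=CC[C@@]2(C)CC[C@@](O[Si](C)(C)C)(C(C)C)[C@H]12 | intermediate
20 | 5,8-epidioxide of 19 (peroxide bridge on the face opposite the 3a-CH3) | CC(C)(C)[Si](C)(C)O[C@]13OO[C@H](C(C)=C1)C[C@@]2(C)CC[C@@](O[Si](C)(C)C)(C(C)C)[C@H]32 | intermediate
21 | (1R,3aR,5S,8aR)-5-hydroxy-3a,6-dimethyl-1-(propan-2-yl)-1-[(trimethylsilyl)oxy]-2,3,3a,4,5,8a-hexahydroazulen-8(1H)-one | O=C1C=C(C)[C@@H](O)C[C@@]2(C)CC[C@@](O[Si](C)(C)C)(C(C)C)[C@H]12 | intermediate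
22 | (1R,3aR,5S,8aR)-1,5-dihydroxy-3a,6-dimethyl-1-(propan-2-yl)-2,3,3a,4,5,8a-hexahydroazulen-8(1H)-one | O=C1C=C(C)[C@@H](O)C[C@@]2(C)CC[C@@](O)(C(C)C)[C@H]12 | intermediate
23 | 5-O-tert-butyldimethylsilyl ether of 22 | O=C1C=C(C)[C@@H](O[Si](C)(C)C(C)(C)C)C[C@@]2(C)CC[C@@](O)(C(C)C)[C@H]12 | intermediate
24 | (1R,3aR,5S,8S,8aS)-5-[(tert-butyldimethylsilyl)oxy]-3a,6-dimethyl-1-(propan-2-yl)-1,2,3,3a,4,5,8,8a-octahydroazulene-1,8-diol | O[C@H]1C=C(C)[C@@H](O[Si](C)(C)C(C)(C)C)C[C@@]2(C)CC[C@@](O)(C(C)C)[C@H]12 | intermediate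
25 | vanillic acid | COc1cc(C(=O)O)ccc1O | starting material
26 | tert-butyldimethylsilyl 4-[(tert-butyldimethylsilyl)oxy]-3-methoxybenzoate | COc1cc(C(=O)O[Si](C)(C)C(C)(C)C)ccc1O[Si](C)(C)C(C)(C)C | intermediate
27 | 4-[(tert-butyldimethylsilyl)oxy]-3-methoxybenzoic acid | COc1cc(C(=O)O)ccc1O[Si](C)(C)C(C)(C)C | intermediate
28 | mixed anhydride of 27 with 2,4,6-trichlorobenzoic acid | COc1cc(C(=O)OC(=O)c2c(Cl)cc(Cl)cc2Cl)ccc1O[Si](C)(C)C(C)(C)C | intermediate
29 | bis-silylated ester (5-O-TBS, aryl O-TBS) | COc1cc(C(=O)O[C@H]2C=C(C)[C@@H](O[Si](C)(C)C(C)(C)C)C[C@@]3(C)CC[C@@](O)(C(C)C)[C@H]23)ccc1O[Si](C)(C)C(C)(C)C | intermediate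
30 | (1R,3aR,5S,8S,8aS)-1,5-dihydroxy-3a,6-dimethyl-1-(propan-2-yl)-1,2,3,3a,4,5,8,8a-octahydroazulen-8-yl 4-hydroxy-3-methoxybenzoate | COc1cc(C(=O)O[C@H]2C=C(C)[C@@H](O)C[C@@]3(C)CC[C@@](O)(C(C)C)[C@H]23)ccc1O | target

**Step count and risks**

Total step count: 15. Longest linear sequence: 14 (steps 1–12, 14, 15; step 13 is a one-step side branch).

Steps most likely to fail:

Step 4. The hydrogen-bond-directed delivery has to compete with attack on the face opposite the angular methyl, and the tertiary hydroxyl, tied to the bulky osmate ester, may silylate too slowly, so that the two tertiary oxygens are no longer told apart. The fallback sets out from 9 and returns at 12. Directed dihydroxylation with OsO4/TMEDA followed by aq. Na2SO3 work-up should give the free all-cis triol F1. Exhaustive silylation with N-(trimethylsilyl)imidazole (60 °C) should cover the secondary C1 and the tertiary C2 hydroxyl but not the C8a hydroxyl, which sits on the ring fusion next to the quaternary carbon, giving bis-silyl ether F2. K2CO3 in MeOH at 0 °C then removes only the secondary silyl ether and delivers 12. The distinction then rests on steric discrimination instead of on the osmate mask.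

Step 6. The neopentyl-type mesylate may ionize slowly under the organoaluminium conditions, and Lewis-acid-induced loss or oxygen-to-oxygen shift of the tertiary silyl ether could overtake the ring-bond shift. The fallback sets out from 13 and returns at 14. Citric acid in MeOH/H2O removes the silyl ether to give triol monomesylate F3. Buffered solvolysis (LiClO4, CaCO3, aqueous THF, 50 °C) is a pinacol-type shift without Lewis acid, whose cation-like transition state should favour migration of the fully substituted C4a over the C3 methylene; it gives hydroxy ketone F4. N-(trimethylsilyl)imidazole then returns 14.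

Step 10. Ene reaction or attack of singlet oxygen on the wrong face of the diene may compete, and the endoperoxide may fragment by base (Kornblum–DeLaMare) to the enedione. The fallback sets out from 19 and returns at 21. Kinetic protodesilylation (Bu4NF, AcOH, THF, –78 °C) protonates C7 and should give the deconjugated β,γ-unsaturated ketone F5. Epoxidation with mCPBA/NaHCO3 on the face opposite the angular methyl gives epoxide F6. DBU opens the epoxide by E1cB elimination to the γ-hydroxy enone 21, which is desilylated with citric acid as in step 10 to give 22.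

Further compounds
F1 | step 4 | all-cis 4a-methyl-2-(propan-2-yl)decahydronaphthalene-1,2,8a-triol (configuration as 12) | O[C@@]1(C(C)C)CC[C@]2(C)CCCC[C@]2(O)[C@H]1O
F2 | step 4 | 1,2-bis-O-trimethylsilyl ether of F1 (8a-OH free) | C[Si](C)(C)O[C@@]1(C(C)C)CC[C@]2(C)CCCC[C@]2(O)[C@H]1O[Si](C)(C)C
F3 | step 6 | 2,8a-dihydroxy-4a-methyl-2-(propan-2-yl)decahydronaphthalen-1-yl methanesulfonate (desilylated 13) | O[C@@]1(C(C)C)CC[C@]2(C)CCCC[C@]2(O)[C@H]1OS(C)(=O)=O
F4 | step 6 | trans-fused 1-hydroxy-3a-methyl-1-(propan-2-yl)octahydroazulen-8(1H)-one (desilylated 14) | O=C1CCCC[C@@]2(C)CC[C@@](O)(C(C)C)[C@H]12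
F5 | step 10 | 3a,6-dimethyl-1-(propan-2-yl)-1-[(trimethylsilyl)oxy]-2,3,3a,4,7,8a-hexahydroazulen-8(1H)-one (C5=C6 isomer of 18) | O=C1CC(C)=CC[C@@]2(C)CC[C@@](O[Si](C)(C)C)(C(C)C)[C@H]12
F6 | step 10 | 5,6-epoxide of F5 (oxygen on the face opposite the 3a-CH3) | O=C1C[C@@]3(C)O[C@H]3C[C@@]2(C)CC[C@@](O[Si](C)(C)C)(C(C)C)[C@H]12
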